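**Plan**

- Retrosynthesis: the two lactam carbonyls, both phenols and N7–H are unmasked last (two methyl imidate ethers, two silyl ethers, one N7 carbamate). Then the ketone carbon–aryl bond is cut, then the C6–CHO bond, then the C5–aryl bond.
- Enabling feature: the ketone carbon bridges pyrrole C6 of the pyrrolo[2,3-d]pyrimidine and a guaiacyl ring. Its obvious precursors, a C6 formyl carbon and a bromine-bearing aryl carbon, are both electrophiles, so they are united by turning the formyl C–H into an acyl radical that nickel couples with the aryl bromide.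
- Forward: the bicyclic core is bought intact and no ring is built. The order is C4/C2 methoxylation, C5 iodination, C5 Suzuki arylation, N7 Boc protection, C6 lithiation–formylation, acyl–aryl coupling, one-pot acid deprotection. One bromophenol supplies both aryl rings.
- Stereochemistry: none; the target is achiral.

Key step: step 8

Assumption: the target is taken as the 2,4-dioxo (lactam) tautomer with hydrogen on N1, N3 and N7, as drawn. An N7 Boc group is added to the key-step partners so that a 2-formylpyrrolide cannot chelate nickel.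

**Step 1**
Reactants: 1 2,4-dichloro-7H-pyrrolo[2,3-d]pyrimidine
Product: 3 2,4-dimethoxy-7H-pyrrolo[2,3-d]pyrimidine, via 2-chloro-4-methoxy-7H-pyrrolo[2,3-d]pyrimidine 2 (not isolated)
Conditions: NaOMe (6 equiv), MeOH, sealed vessel, 110 °C
Reagents that add atoms: sodium methoxide, [Na+].[O-]C
Why: Twofold nucleophilic aromatic substitution (SNAr) by methoxide, at C4 first and at C2 under forcing conditions, is the established entry to 2,4-dimethoxy-7-deazapurines, and the N7 anion formed in base slows but should not stop the second displacement.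

**Step 2**
Reactants: 3 2,4-dimethoxy-7H-pyrrolo[2,3-d]pyrimidine
Product: 4 5-iodo-2,4-dimethoxy-7H-pyrrolo[2,3-d]pyrimidine
Conditions: NIS (1.05 equiv), DMF, 0 °C → rt, dark
Reagents that add atoms: N-iodosuccinimide, O=C1CCC(=O)N1I
Why: Electrophilic aromatic iodination of the electron-rich pyrrole ring should go to C5, the β-position that is the normal site of halogenation in 7-deazapurines.

**Step 3**
Reactants: 5 4-bromo-2-methoxyphenol
Product: 6 (4-bromo-2-methoxyphenoxy)(tert-butyl)dimethylsilane
Conditions: TBSCl, imidazole, DMF, rt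
Reagents that add atoms: tert-butyldimethylsilyl chloride, CC(C)(C)[Si](C)(C)Cl
Why: Imidazole-mediated silyl ether formation on a phenol is routine and installs a protecting group that carries only strong primary C–H bonds, as the later hydrogen-abstraction step requires.

**Step 4**
Reactants: 6 (4-bromo-2-methoxyphenoxy)(tert-butyl)dimethylsilane
Product: 7 tert-butyl[2-methoxy-4-(4,4,5,5-tetramethyl-1,3,2-dioxaborolan-2-yl)phenoxy]dimethylsilane
Conditions: B2pin2, Pd(dppf)Cl2 (3 mol %), KOAc, 1,4-dioxane, 90 °C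
Reagents that add atoms: bis(pinacolato)diboron, CC1(C)OB(OC1(C)C)B1OC(C)(C)C(C)(C)O1
Why: Miyaura borylation of an electron-rich aryl bromide with the weak base KOAc should leave the aryl silyl ether untouched.

**Step 5**
Reactants: 4 5-iodo-2,4-dimethoxy-7H-pyrrolo[2,3-d]pyrimidine; 7 tert-butyl[2-methoxy-4-(4,4,5,5-tetramethyl-1,3,2-dioxaborolan-2-yl)phenoxy]dimethylsilane
Product: 8 5-[4-(tert-butyldimethylsilyloxy)-3-methoxyphenyl]-2,4-dimethoxy-7H-pyrrolo[2,3-d]pyrimidine
Conditions: Pd(PPh3)4 (5 mol %), Na2CO3, DME/H2O (4:1), 80 °C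
Reagents that add atoms: none
Why: Suzuki–Miyaura coupling of 5-iodo-7-deazapurines with free N7–H is routine, and the mild carbonate base at moderate temperature should preserve the aryl silyl ether.

**Step 6**
Reactants: 8 5-[4-(tert-butyldimethylsilyloxy)-3-methoxyphenyl]-2,4-dimethoxy-7H-pyrrolo[2,3-d]pyrimidine
Product: 9 tert-butyl 5-[4-(tert-butyldimethylsilyloxy)-3-methoxyphenyl]-2,4-dimethoxy-7H-pyrrolo[2,3-d]pyrimidine-7-carboxylate
Conditions: Boc2O, DMAP (10 mol %), MeCN, rt
Reagents that add atoms: di-tert-butyl dicarbonate, CC(C)(C)OC(=O)OC(=O)OC(C)(C)C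
Why: DMAP-catalysed N-acylation (carbamate formation) at N7, the only N–H, gives a group that directs C6 lithiation, masks the acidic N–H for the nickel step and is placed after the Suzuki coupling because aqueous base would remove it.

**Step 7**
Reactants: 9 tert-butyl 5-[4-(tert-butyldimethylsilyloxy)-3-methoxyphenyl]-2,4-dimethoxy-7H-pyrrolo[2,3-d]pyrimidine-7-carboxylate
Product: 12 tert-butyl 5-[4-(tert-butyldimethylsilyloxy)-3-methoxyphenyl]-6-formyl-2,4-dimethoxy-7H-pyrrolo[2,3-d]pyrimidine-7-carboxylate, via C6-lithio carbamate 10 (not isolated), via lithium hemiaminal alkoxide 11 (not isolated)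
Conditions: LiN(iPr)2 (LDA, commercial solution, 1.3 equiv), THF, −78 °C; DMF (3 equiv), −78 °C; AcOH, −78 °C → rt
Reagents that add atoms: N,N-dimethylformamide, CN(C)C=O (formyl carbon and oxygen); LiN(iPr)2, [Li]N(C(C)C)C(C)C (lithium of 10 and 11 only)
Why: Carbamate-directed α-lithiation of an N-Boc pyrrole (directed metalation), followed by formylation with DMF, should act at C6–H, the only pyrrole C–H and one acidified by both the carbamate and the fused pyrimidine, and the cold acidic quench releases the aldehyde before the carbamate can migrate.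

**Step 8**
Reactants: 12 tert-butyl 5-[4-(tert-butyldimethylsilyloxy)-3-methoxyphenyl]-6-formyl-2,4-dimethoxy-7H-pyrrolo[2,3-d]pyrimidine-7-carboxylate; 6 (4-bromo-2-methoxyphenoxy)(tert-butyl)dimethylsilane
Product: 13 tert-butyl 6-[4-(tert-butyldimethylsilyloxy)-3-methoxybenzoyl]-5-[4-(tert-butyldimethylsilyloxy)-3-methoxyphenyl]-2,4-dimethoxy-7H-pyrrolo[2,3-d]pyrimidine-7-carboxylate
Conditions: 6 (2 equiv), (NBu4)4W10O32 (2 mol %), NiBr2(dme) (10 mol %), 4,4′-di-tert-butyl-2,2′-bipyridine (10 mol %), K3PO4 (anhydrous, 1.5 equiv), degassed MeCN, 390 nm LEDs, 25 °C (fan cooling)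
Reagents that add atoms: none
Why: Near-ultraviolet excitation of decatungstate gives an oxygen-centred excited state that abstracts the formyl hydrogen of 12; the C6 aroyl radical is captured by the aryl nickel bromide formed from 6 and low-valent bipyridine-ligated nickel, and the acyl(aryl)nickel species reductively eliminates the carbonyl–aryl bond while reduced decatungstate returns its electron to nickel and K3PO4 takes up HBr. The closest known reaction type is the decatungstate/nickel acylation of aryl bromides with aromatic aldehydes. No ring is closed and no stereocentre is formed; one skeletal C–C bond is made. The step needs hydrogen abstraction at the formyl C–H only, which is secured because that bond is the weakest and most hydridic in 12 and 6, the alternatives being strong primary C–H bonds of methoxy, silyl-methyl and tert-butyl groups. An aroyl radical conjugated to the pyrrole loses CO slowly, so the carbonyl carbon is kept, and its position is fixed because the formyl group was placed at C6 by directed lithiation. The N7 carbamate keeps a 2-formylpyrrolide from binding nickel as an N,O-chelate and shuts off N-arylation.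

**Step 9**
Reactants: 13 tert-butyl 6-[4-(tert-butyldimethylsilyloxy)-3-methoxybenzoyl]-5-[4-(tert-butyldimethylsilyloxy)-3-methoxyphenyl]-2,4-dimethoxy-7H-pyrrolo[2,3-d]pyrimidine-7-carboxylate
Product: 15 rigidin D [6-(4-hydroxy-3-methoxybenzoyl)-5-(4-hydroxy-3-methoxyphenyl)-1H-pyrrolo[2,3-d]pyrimidine-2,4(3H,7H)-dione], via N7-unprotected 2,4-dimethoxy bisphenol 14 (not isolated)
Conditions: 6 M aq HCl, 1,4-dioxane, 90 °C
Reagents that add atoms: water, O (the two lactam oxygens on the addition–elimination pathway)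
Why: Acidolysis of the Boc group, acid-catalysed desilylation of the aryl silyl ethers and hydrolysis of the two imidate-type methyl ethers (addition–elimination at C4 and C2) should run in one pot, while the aryl methyl ethers, which need far stronger dealkylating agents, remain.

**Compound list**

1 | 2,4-dichloro-7H-pyrrolo[2,3-d]pyrimidine | Clc1nc(Cl)c2cc[nH]c2n1 | starting material
2 | 2-chloro-4-methoxy-7H-pyrrolo[2,3-d]pyrimidine | COc1nc(Cl)nc2[nH]ccc12 | intermediate
3 | 2,4-dimethoxy-7H-pyrrolo[2,3-d]pyrimidine | COc1nc(OC)c2cc[nH]c2n1 | intermediate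
4 | 5-iodo-2,4-dimethoxy-7H-pyrrolo[2,3-d]pyrimidine | COc1nc(OC)c2c(I)c[nH]c2n1 | intermediate
5 | 4-bromo-2-methoxyphenol | COc1cc(Br)ccc1O | starting material
6 | (4-bromo-2-methoxyphenoxy)(tert-butyl)dimethylsilane | COc1cc(Br)ccc1O[Si](C)(C)C(C)(C)C | intermediate
7 | tert-butyl[2-methoxy-4-(4,4,5,5-tetramethyl-1,3,2-dioxaborolan-2-yl)phenoxy]dimethylsilane | COc1cc(B2OC(C)(C)C(C)(C)O2)ccc1O[Si](C)(C)C(C)(C)C | intermediate
8 | 5-[4-(tert-butyldimethylsilyloxy)-3-methoxyphenyl]-2,4-dimethoxy-7H-pyrrolo[2,3-d]pyrimidine | COc1nc(OC)c2c(-c3ccc(O[Si](C)(C)C(C)(C)C)c(OC)c3)c[nH]c2n1 | intermediate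
9 | tert-butyl 5-[4-(tert-butyldimethylsilyloxy)-3-methoxyphenyl]-2,4-dimethoxy-7H-pyrrolo[2,3-d]pyrimidine-7-carboxylate | COc1nc(OC)c2c(-c3ccc(O[Si](C)(C)C(C)(C)C)c(OC)c3)cn(C(=O)OC(C)(C)C)c2n1 | intermediate
10 | tert-butyl 5-[4-(tert-butyldimethylsilyloxy)-3-methoxyphenyl]-6-lithio-2,4-dimethoxy-7H-pyrrolo[2,3-d]pyrimidine-7-carboxylate | COc1nc(OC)c2c(-c3ccc(O[Si](C)(C)C(C)(C)C)c(OC)c3)c([Li])n(C(=O)OC(C)(C)C)c2n1 | intermediate
11 | lithium alkoxide of tert-butyl 5-[4-(tert-butyldimethylsilyloxy)-3-methoxyphenyl]-6-[(dimethylamino)(hydroxy)methyl]-2,4-dimethoxy-7H-pyrrolo[2,3-d]pyrimidine-7-carboxylate | COc1nc(OC)c2c(-c3ccc(O[Si](C)(C)C(C)(C)C)c(OC)c3)c(C(O[Li])N(C)C)n(C(=O)OC(C)(C)C)c2n1 | intermediate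
12 | tert-butyl 5-[4-(tert-butyldimethylsilyloxy)-3-methoxyphenyl]-6-formyl-2,4-dimethoxy-7H-pyrrolo[2,3-d]pyrimidine-7-carboxylate | COc1nc(OC)c2c(-c3ccc(O[Si](C)(C)C(C)(C)C)c(OC)c3)c(C=O)n(C(=O)OC(C)(C)C)c2n1 | intermediate
13 | tert-butyl 6-[4-(tert-butyldimethylsilyloxy)-3-methoxybenzoyl]-5-[4-(tert-butyldimethylsilyloxy)-3-methoxyphenyl]-2,4-dimethoxy-7H-pyrrolo[2,3-d]pyrimidine-7-carboxylate | COc1nc(OC)c2c(-c3ccc(O[Si](C)(C)C(C)(C)C)c(OC)c3)c(C(=O)c3ccc(O[Si](C)(C)C(C)(C)C)c(OC)c3)n(C(=O)OC(C)(C)C)c2n1 | intermediate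
14 | (4-hydroxy-3-methoxyphenyl)[5-(4-hydroxy-3-methoxyphenyl)-2,4-dimethoxy-7H-pyrrolo[2,3-d]pyrimidin-6-yl]methanone | COc1nc(OC)c2c(-c3ccc(O)c(OC)c3)c(C(=O)c3ccc(O)c(OC)c3)[nH]c2n1 | intermediate
15 | rigidin D, 6-(4-hydroxy-3-methoxybenzoyl)-5-(4-hydroxy-3-methoxyphenyl)-1H-pyrrolo[2,3-d]pyrimidine-2,4(3H,7H)-dione | COc1cc(C(=O)c2[nH]c3[nH]c(=O)[nH]c(=O)c3c2-c2ccc(O)c(OC)c2)ccc1O | target

**Step count**

Total: 9 steps. Longest linear sequence: 7 steps (1 → 3 → 4 → 8 → 9 → 12 → 13 → 15; the branch from 5 through 6 and 7 is equally long).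

**Steps most likely to fail**

1. Step 8 (key step). Hydrogen abstraction at a formyl group crowded by the N7 carbamate and the C5 aryl ring may be slow, so that hydrodebromination of the bromide and erosion of the carbamate under irradiation outrun the coupling. The fallback reverses the polarity at C6 with known chemistry and sets out from 9. Commercial vanillic acid would be coupled with MeNHOMe·HCl (EDC·HCl, HOBt, iPr2NEt, CH2Cl2) to 4-hydroxy-N,3-dimethoxy-N-methylbenzamide F1 and silylated (TBSCl, imidazole) to 4-(tert-butyldimethylsilyloxy)-N,3-dimethoxy-N-methylbenzamide F2. Carbanion 10, generated from 9 as in step 7, would be acylated with this Weinreb amide at −78 °C to give the chelated lithium N-methoxy-N-methyl hemiaminal alkoxide F3, which collapses on cold AcOH quench to ketone 13, where the route is rejoined.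

2. Step 7. The Boc group may shift from N7 to the C6 carbanion, or the alkoxide adduct may close onto the carbamate before the quench. The fallback replaces deprotometalation by electrophilic substitution and sets out from 8. Vilsmeier–Haack formylation (POCl3, DMF, 0 → 50 °C) at C6, the only free pyrrole carbon, would give the C6 N,N-dimethyliminium chloride F4. Hydrolysis with aqueous NaOAc gives 5-[4-(tert-butyldimethylsilyloxy)-3-methoxyphenyl]-2,4-dimethoxy-7H-pyrrolo[2,3-d]pyrimidine-6-carbaldehyde F5. Boc2O with catalytic DMAP then gives 12, where the route is rejoined.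

3. Step 9. Hydrolysis of the C2 methyl imidate may stall, or cleavage of the aryl methyl ethers may set in when the acid is pushed. The fallback is staged, with nucleophilic O-demethylation in place of hydrolysis, and sets out from 13. K2CO3 in MeOH at room temperature would remove the activated N7 carbamate and both aryl silyl ethers to give 14, now isolated. NaI in AcOH at 90 °C would then dealkylate the two imidate methyl ethers by SN2 attack of iodide on the methyl carbons, which aryl methyl ethers do not undergo under these conditions, and deliver 15. This fallback makes no compound outside the list (F0).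

**Further compounds**

F1 | step 8 | 4-hydroxy-N,3-dimethoxy-N-methylbenzamide | CON(C)C(=O)c1ccc(O)c(OC)c1
F2 | step 8 | 4-(tert-butyldimethylsilyloxy)-N,3-dimethoxy-N-methylbenzamide | CON(C)C(=O)c1ccc(O[Si](C)(C)C(C)(C)C)c(OC)c1
F3 | step 8 | lithium alkoxide of the N-methoxy-N-methyl hemiaminal formed from 10 and F2 | COc1nc(OC)c2c(-c3ccc(O[Si](C)(C)C(C)(C)C)c(OC)c3)c(C(O[Li])(N(C)OC)c3ccc(O[Si](C)(C)C(C)(C)C)c(OC)c3)n(C(=O)OC(C)(C)C)c2n1
F4 | step 7 | {5-[4-(tert-butyldimethylsilyloxy)-3-methoxyphenyl]-2,4-dimethoxy-7H-pyrrolo[2,3-d]pyrimidin-6-yl}methylidene(dimethyl)ammonium chloride | C[N+](C)=Cc1[nH]c2nc(OC)nc(OC)c2c1-c1ccc(O[Si](C)(C)C(C)(C)C)c(OC)c1.[Cl-]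
F5 | step 7 | 5-[4-(tert-butyldimethylsilyloxy)-3-methoxyphenyl]-2,4-dimethoxy-7H-pyrrolo[2,3-d]pyrimidine-6-carbaldehyde | COc1nc(OC)c2c(-c3ccc(O[Si](C)(C)C(C)(C)C)c(OC)c3)c(C=O)[nH]c2n1
F0 | step 9 | none | none
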